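Ring A is built last. Its pattern (O at C4 and C6, H at C5 and C7) is that of a 4-alkoxy-2-pyrone (C5, C6, C7, C7a) joined to an alkyne (C3a, C4) through C1–C2–C3. Heating acylpyrone 17 should therefore, in one operation, close ring B (C7a–C3a) and ring A (C4–C5), expel CO2 and leave boron on C4 as the latent hydroxyl. Precursor 17 is a 6-acyl-4-isopropoxy-2-pyrone whose ketone is C1, with ring D on the epimerisable C2, ring C on the preset C3 stereocentre and an alkynyl pinacolboronate terminus. Ring E is attached afterwards by benzyl addition to C1 and dehydration.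

Key step: step 11

Remarks on the chemistry (assumptions)
- C2 lies between the C1 carbonyl and ring D and is configurationally labile. Compounds 14–18 are therefore carried as C2 epimers (C2 undefined in their SMILES); only C3 is controlled before the indanone stage, and C2 is fixed as trans in 19.
- The sense of induction of the copper/pybox catalyst in step 9 is assumed. Pybox here is 2,6-bis(4-phenyl-4,5-dihydro-1,3-oxazol-2-yl)pyridine, and the antipode that gives (3R)-14 is to be used.
- The spatial arrangement at C3 never changes after step 9. Its CIP descriptor does change with the neighbouring atoms: R in 14–17 and 19, S in 18 and in 20–29.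
- All phenols are isopropyl ethers: they should survive 165 °C, LDA and organometallic reagents, and BCl3 removes them beside the ring E methyl ether. The boronate is installed last and 17 is used without chromatography, because alkynyl pinacolboronates hydrolyse on silica.

Step 1
Reactants: 1 triacetic acid lactone (4-hydroxy-6-methyl-2H-pyran-2-one)
Product: 2 4-isopropoxy-6-methyl-2H-pyran-2-one
Conditions: iPrOH, PPh3, DIAD, THF, 0 °C → rt
Reagents that add atoms: propan-2-ol, CC(C)O
Why: Mitsunobu etherification of the strongly acidic C4 hydroxyl occurs on oxygen and gives the 4-alkoxy-2-pyrone whose oxygen becomes O–C6 and whose methyl carbon becomes C1.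

Step 2
Reactants: 2 4-isopropoxy-6-methyl-2H-pyran-2-one
Product: 3 4-isopropoxy-2-oxo-2H-pyran-6-carbaldehyde
Conditions: SeO2, 1,4-dioxane, 160 °C (sealed tube)
Reagents that add atoms: selenium dioxide, O=[Se]=O
Why: Riley oxidation (ene reaction, then [2,3]-shift) of the activated allylic-type C6 methyl group stops at the aldehyde, as established for 4-alkoxy-6-methyl-2-pyrones.

Step 3
Reactants: 4 3,5-dihydroxybenzyl alcohol
Product: 5 3,5-diisopropoxybenzyl alcohol
Conditions: 2-bromopropane, K2CO3, DMF, 70 °C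
Reagents that add atoms: 2-bromopropane, CC(C)Br
Why: Williamson etherification is selective for the two phenoxides because carbonate does not deprotonate the benzylic alcohol.

Step 4
Reactants: 5 3,5-diisopropoxybenzyl alcohol
Product: 6 3,5-diisopropoxybenzyl chloride
Conditions: SOCl2, DMF (cat.), CH2Cl2, 0 °C
Reagents that add atoms: thionyl chloride, O=S(Cl)Cl
Why: Chlorodehydroxylation through the chlorosulfite ester converts the primary benzylic alcohol into the chloride while the aryl isopropyl ethers are inert.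

Step 5
Reactants: 6 3,5-diisopropoxybenzyl chloride; 3 4-isopropoxy-2-oxo-2H-pyran-6-carbaldehyde
Product: 8 6-[2-(3,5-diisopropoxyphenyl)-1-hydroxyethyl]-4-isopropoxy-2H-pyran-2-one (racemic), via Grignard reagent 7 (not isolated)
Conditions: Mg, THF, 0 °C; then 3, THF, −78 °C; aq. NH4Cl
Reagents that add atoms: none
Why: Grignard 1,2-addition to the aldehyde, which at −78 °C is far more electrophilic than the vinylogous ester carbonyl of the pyrone, forms the C1–C2 bond; the racemic carbinol centre is removed in the next step.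

Step 6
Reactants: 8 6-[2-(3,5-diisopropoxyphenyl)-1-hydroxyethyl]-4-isopropoxy-2H-pyran-2-one
Product: 9 6-[(3,5-diisopropoxyphenyl)acetyl]-4-isopropoxy-2H-pyran-2-one
Conditions: Dess–Martin periodinane, CH2Cl2, rt
Reagents that add atoms: none
Why: Dess–Martin oxidation under neutral conditions converts the secondary carbinol into the arylacetyl ketone without touching the pyrone or the ethers.

Step 7
Reactants: 10 2,4-dihydroxybenzaldehyde
Product: 11 2,4-diisopropoxybenzaldehyde
Conditions: 2-bromopropane, K2CO3, DMF, 80 °C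
Reagents that add atoms: 2-bromopropane, CC(C)Br
Why: Williamson etherification, with heating so that the hydrogen-bonded hydroxyl next to the aldehyde is alkylated as well.

Step 8
Reactants: 11 2,4-diisopropoxybenzaldehyde
Product: 13 1-(2,4-diisopropoxyphenyl)prop-2-yn-1-yl acetate (racemic), via magnesium alkoxide 12 (not isolated)
Conditions: HC≡CMgBr, THF, 0 °C; then Ac2O, 0 °C → rt
Reagents that add atoms: ethynylmagnesium bromide, C#C[Mg]Br; acetic anhydride, CC(=O)OC(C)=O
Why: Grignard addition of the acetylide and acylation of the magnesium alkoxide in the same flask give the racemic propargylic acetate, whose configuration is irrelevant because this centre becomes planar in the copper allenylidene.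

Step 9
Reactants: 9 6-[(3,5-diisopropoxyphenyl)acetyl]-4-isopropoxy-2H-pyran-2-one; 13 1-(2,4-diisopropoxyphenyl)prop-2-yn-1-yl acetate
Product: 14 6-[(3R)-2-(3,5-diisopropoxyphenyl)-3-(2,4-diisopropoxyphenyl)pent-4-ynoyl]-4-isopropoxy-2H-pyran-2-one (C2 epimers)
Conditions: Cu(MeCN)4BF4 (5 mol %), Ph-pybox (6 mol %), iPr2NEt, MeOH, −20 °C
Reagents that add atoms: none
Why: Proposed new method: monovalent copper with the pybox ligand converts the terminal alkyne of 13 into a copper acetylide that ionises to a copper allenylidene, and the amine-generated enol(ate) of 9, made unusually acidic by ring D and the pyranonyl carbonyl, attacks the γ-carbon on the face left open by the ligand, which sets C3 (3R), before protonolysis releases 14; the closest known reaction type is the copper-catalysed asymmetric propargylic substitution of 1-arylpropargyl esters with β-keto esters, 1,3-diketones or ketone enamines, the mono-ketone pronucleophile being the untested element, and the C2 epimer mixture is of no consequence.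

Step 10
Reactants: 14 6-[(3R)-2-(3,5-diisopropoxyphenyl)-3-(2,4-diisopropoxyphenyl)pent-4-ynoyl]-4-isopropoxy-2H-pyran-2-one
Product: 17 6-[(3R)-2-(3,5-diisopropoxyphenyl)-3-(2,4-diisopropoxyphenyl)-5-(4,4,5,5-tetramethyl-1,3,2-dioxaborolan-2-yl)pent-4-ynoyl]-4-isopropoxy-2H-pyran-2-one (C2 epimers), via dilithium enolate acetylide 15 (not isolated), via lithium alkynylborate 16 (not isolated)
Conditions: LDA (2.2 equiv), THF, −78 °C; iPrOBpin, −78 °C; HCl·Et2O (2.1 equiv), −78 °C → rt; filtration, used crude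
Reagents that add atoms: 2-isopropoxy-4,4,5,5-tetramethyl-1,3,2-dioxaborolane, CC(C)OB1OC(C)(C)C(C)(C)O1
Why: Lithium acetylide borylation: the first equivalent of LDA turns the acidic C2–H ketone into its enolate, which shields ketone and pyrone, the second metalates the alkyne, the acetylide adds to the borate ester, and anhydrous HCl collapses the ate complex and reprotonates the enolate, C3 being neither acidic nor involved.

Step 11
Reactants: 17 6-[(3R)-2-(3,5-diisopropoxyphenyl)-3-(2,4-diisopropoxyphenyl)-5-(4,4,5,5-tetramethyl-1,3,2-dioxaborolan-2-yl)pent-4-ynoyl]-4-isopropoxy-2H-pyran-2-one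
Product: 19 (2S,3R)-2-(3,5-diisopropoxyphenyl)-3-(2,4-diisopropoxyphenyl)-6-isopropoxy-4-(4,4,5,5-tetramethyl-1,3,2-dioxaborolan-2-yl)-2,3-dihydro-1H-inden-1-one (trans), via bridged bicyclic lactone 18 (not isolated)
Conditions: mesitylene (0.01 M), 165 °C, Ar; then DBU (10 mol %), rt
Reagents that add atoms: none
Why: The 2-pyrone serves as the diene through its C3 and C6 termini and the tethered alkynylboronate as the dienophile in a thermal [4+2] cycloaddition that forms C7a–C3a and C5–C4 and gives the bridged lactone 18, which loses CO2 by retro-[4+2] so that ring A emerges aromatic. The closest known reaction types are the thermal cycloaddition of 2-pyrones with alkynylboronates with extrusion of carbon dioxide and the intramolecular pyrone–alkyne Diels–Alder reaction. Ring B closes as a five-membered ring in the fused mode, bond C7a–C3a joining the tether-bearing pyrone carbon to the proximal alkyne carbon, and ring A closes as the six-membered cycloadduct ring that is then aromatised. No stereocentre is created: the two bridgehead centres of 18 vanish on aromatisation, C3 is a spectator under neutral thermal conditions, and C2 equilibrates through the enol (completed by catalytic DBU) to the trans arrangement imposed by the C3 aryl group. The step needs regioselectivity (boron at C4, isopropoxy at C6), which the three-atom tether C1–C2–C3 secures because the bridged orientation is geometrically out of reach; high dilution and exclusion of water and metal residues guard against intermolecular addition, protodeboronation and enol–alkyne cycloisomerisation.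

Step 12
Reactants: 19 (2S,3R)-2-(3,5-diisopropoxyphenyl)-3-(2,4-diisopropoxyphenyl)-6-isopropoxy-4-(4,4,5,5-tetramethyl-1,3,2-dioxaborolan-2-yl)-2,3-dihydro-1H-inden-1-one
Product: 20 (2S,3S)-2-(3,5-diisopropoxyphenyl)-3-(2,4-diisopropoxyphenyl)-4-hydroxy-6-isopropoxy-2,3-dihydro-1H-inden-1-one
Conditions: NaBO3·4H2O, THF/H2O, rt
Reagents that add atoms: sodium perborate, [Na+].[Na+].O[B-]1(O)OO[B-](O)(O)OO1
Why: Perborate oxidation of the aryl boronate (1,2-shift of C4 from boron to oxygen) reveals the C4 phenol under conditions too mild to hydroxylate the ketone α-position.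

Step 13
Reactants: 20 (2S,3S)-2-(3,5-diisopropoxyphenyl)-3-(2,4-diisopropoxyphenyl)-4-hydroxy-6-isopropoxy-2,3-dihydro-1H-inden-1-one
Product: 21 (2S,3S)-2-(3,5-diisopropoxyphenyl)-3-(2,4-diisopropoxyphenyl)-4,6-diisopropoxy-2,3-dihydro-1H-inden-1-one
Conditions: 2-bromopropane, K2CO3, DMF, 50 °C, Ar
Reagents that add atoms: 2-bromopropane, CC(C)Br
Why: Williamson etherification of the single phenol gives the fully protected indanone, and the mild base can only reinforce the trans arrangement at C2.

Step 14
Reactants: 22 vanillin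
Product: 23 4-isopropoxy-3-methoxybenzaldehyde
Conditions: 2-bromopropane, K2CO3, DMF, 70 °C
Reagents that add atoms: 2-bromopropane, CC(C)Br
Why: Williamson etherification of the phenol gives ring E with the protecting pattern (isopropyl beside methyl) that the last step distinguishes.

Step 15
Reactants: 23 4-isopropoxy-3-methoxybenzaldehyde
Product: 24 4-isopropoxy-3-methoxybenzyl alcohol
Conditions: NaBH4, MeOH, 0 °C
Reagents that add atoms: none
Why: Borohydride reduction of the aryl aldehyde to the benzylic alcohol is chemoselective and leaves both ethers alone.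

Step 16
Reactants: 24 4-isopropoxy-3-methoxybenzyl alcohol
Product: 25 4-isopropoxy-3-methoxybenzyl chloride
Conditions: SOCl2, CH2Cl2, 0 °C; used fresh
Reagents that add atoms: thionyl chloride, O=S(Cl)Cl
Why: Chlorodehydroxylation through the chlorosulfite ester is fast for this electron-rich benzylic alcohol, and the labile chloride is taken on at once.

Step 17
Reactants: 25 4-isopropoxy-3-methoxybenzyl chloride; 21 (2S,3S)-2-(3,5-diisopropoxyphenyl)-3-(2,4-diisopropoxyphenyl)-4,6-diisopropoxy-2,3-dihydro-1H-inden-1-one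
Product: 28 (1E,2S,3S)-2-(3,5-diisopropoxyphenyl)-3-(2,4-diisopropoxyphenyl)-4,6-diisopropoxy-1-(4-isopropoxy-3-methoxybenzylidene)-2,3-dihydro-1H-indene, via Grignard reagent 26 (not isolated), via tertiary carbinol 27 (not isolated)
Conditions: Mg, THF, 0 °C; CeCl3, THF, −78 °C; then 21, −78 → 0 °C; aq. NH4Cl; then p-TsOH·H2O (cat.), PhMe, rt
Reagents that add atoms: none
Why: Organocerium 1,2-addition of the benzylic nucleophile to the hindered, enolisable ketone avoids deprotonation at C2, and acid-catalysed E1 dehydration of carbinol 27 should then give, under thermodynamic control, the exocyclic styrene with ring E syn to C2 (E), since the Z isomer clashes with the peri C7–H and the endocyclic isomer crowds C1–C2–C3; C2 and C3 are not touched.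

Step 18
Reactants: 28 (1E,2S,3S)-2-(3,5-diisopropoxyphenyl)-3-(2,4-diisopropoxyphenyl)-4,6-diisopropoxy-1-(4-isopropoxy-3-methoxybenzylidene)-2,3-dihydro-1H-indene
Product: 29 (1E,2S,3S)-2-(3,5-dihydroxyphenyl)-3-(2,4-dihydroxyphenyl)-1-(4-hydroxy-3-methoxybenzylidene)-2,3-dihydro-1H-indene-4,6-diol (CNP0122890.1)
Conditions: BCl3, CH2Cl2, −78 → 0 °C; then H2O
Reagents that add atoms: none
Why: Lewis-acid ether cleavage: BCl3 coordinates the ether oxygens and the secondary isopropyl groups leave as 2-chloropropane far faster than the ring E methyl group, so the seven isopropyl ethers should fall while the methyl ether, the alkene geometry and both stereocentres persist.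

Compound list
1 | triacetic acid lactone (4-hydroxy-6-methyl-2H-pyran-2-one) | CC1=CC(O)=CC(=O)O1 | starting material
2 | 4-isopropoxy-6-methyl-2H-pyran-2-one | CC1=CC(OC(C)C)=CC(=O)O1 | intermediate
3 | 4-isopropoxy-2-oxo-2H-pyran-6-carbaldehyde | O=CC1=CC(OC(C)C)=CC(=O)O1 | intermediate
4 | 3,5-dihydroxybenzyl alcohol | OCc1cc(O)cc(O)c1 | starting material
5 | 3,5-diisopropoxybenzyl alcohol | OCc1cc(OC(C)C)cc(OC(C)C)c1 | intermediate
6 | 3,5-diisopropoxybenzyl chloride | ClCc1cc(OC(C)C)cc(OC(C)C)c1 | intermediate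
7 | (3,5-diisopropoxybenzyl)magnesium chloride | Cl[Mg]Cc1cc(OC(C)C)cc(OC(C)C)c1 | intermediate (not isolated)
8 | 6-[2-(3,5-diisopropoxyphenyl)-1-hydroxyethyl]-4-isopropoxy-2H-pyran-2-one (racemic) | OC(Cc1cc(OC(C)C)cc(OC(C)C)c1)C1=CC(OC(C)C)=CC(=O)O1 | intermediate
9 | 6-[(3,5-diisopropoxyphenyl)acetyl]-4-isopropoxy-2H-pyran-2-one | O=C(Cc1cc(OC(C)C)cc(OC(C)C)c1)C1=CC(OC(C)C)=CC(=O)O1 | intermediate
10 | 2,4-dihydroxybenzaldehyde | O=Cc1ccc(O)cc1O | starting material
11 | 2,4-diisopropoxybenzaldehyde | O=Cc1ccc(OC(C)C)cc1OC(C)C | intermediate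
12 | bromomagnesium 1-(2,4-diisopropoxyphenyl)prop-2-yn-1-olate (racemic) | C#CC(O[Mg]Br)c1ccc(OC(C)C)cc1OC(C)C | intermediate (not isolated)
13 | 1-(2,4-diisopropoxyphenyl)prop-2-yn-1-yl acetate (racemic) | CC(=O)OC(C#C)c1ccc(OC(C)C)cc1OC(C)C | intermediate
14 | 6-[(3R)-2-(3,5-diisopropoxyphenyl)-3-(2,4-diisopropoxyphenyl)pent-4-ynoyl]-4-isopropoxy-2H-pyran-2-one (C2 epimers) | CC(C)OC1=CC(=O)OC(=C1)C(=O)C(c1cc(OC(C)C)cc(OC(C)C)c1)[C@@H](c1ccc(OC(C)C)cc1OC(C)C)C#C | intermediate
15 | dilithium enolate/acetylide of 14 (3R) | CC(C)OC1=CC(=O)OC(=C1)C(O[Li])=C(c1cc(OC(C)C)cc(OC(C)C)c1)[C@@H](c1ccc(OC(C)C)cc1OC(C)C)C#C[Li] | intermediate (not isolated)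
16 | lithium enolate of the lithium alkynyl(isopropoxy)pinacolborate (3R) | [Li+].CC(C)OC1=CC(=O)OC(=C1)C(O[Li])=C(c1cc(OC(C)C)cc(OC(C)C)c1)[C@@H](c1ccc(OC(C)C)cc1OC(C)C)C#C[B-]1(OC(C)C)OC(C)(C)C(C)(C)O1 | intermediate (not isolated)
17 | 6-[(3R)-2-(3,5-diisopropoxyphenyl)-3-(2,4-diisopropoxyphenyl)-5-(4,4,5,5-tetramethyl-1,3,2-dioxaborolan-2-yl)pent-4-ynoyl]-4-isopropoxy-2H-pyran-2-one (C2 epimers) | CC(C)OC1=CC(=O)OC(=C1)C(=O)C(c1cc(OC(C)C)cc(OC(C)C)c1)[C@@H](c1ccc(OC(C)C)cc1OC(C)C)C#CB1OC(C)(C)C(C)(C)O1 | intermediate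
18 | bridged cycloadduct: 2-oxabicyclo[2.2.2]octa-5,7-dien-3-one fused to the ring B cyclopentanone (bridgeheads and C2 undefined, C3 as in 17) | O=C1C(c2cc(OC(C)C)cc(OC(C)C)c2)[C@@H](c2ccc(OC(C)C)cc2OC(C)C)C2=C(B3OC(C)(C)C(C)(C)O3)C3C(OC(C)C)=CC12OC3=O | intermediate (not isolated)
19 | (2S,3R)-2-(3,5-diisopropoxyphenyl)-3-(2,4-diisopropoxyphenyl)-6-isopropoxy-4-(4,4,5,5-tetramethyl-1,3,2-dioxaborolan-2-yl)-2,3-dihydro-1H-inden-1-one (trans) | O=C1c2cc(OC(C)C)cc(B3OC(C)(C)C(C)(C)O3)c2[C@H](c2ccc(OC(C)C)cc2OC(C)C)[C@H]1c1cc(OC(C)C)cc(OC(C)C)c1 | intermediate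
20 | (2S,3S)-2-(3,5-diisopropoxyphenyl)-3-(2,4-diisopropoxyphenyl)-4-hydroxy-6-isopropoxy-2,3-dihydro-1H-inden-1-one | O=C1c2cc(OC(C)C)cc(O)c2[C@H](c2ccc(OC(C)C)cc2OC(C)C)[C@H]1c1cc(OC(C)C)cc(OC(C)C)c1 | intermediate
21 | (2S,3S)-2-(3,5-diisopropoxyphenyl)-3-(2,4-diisopropoxyphenyl)-4,6-diisopropoxy-2,3-dihydro-1H-inden-1-one | O=C1c2cc(OC(C)C)cc(OC(C)C)c2[C@H](c2ccc(OC(C)C)cc2OC(C)C)[C@H]1c1cc(OC(C)C)cc(OC(C)C)c1 | intermediate
22 | vanillin | COc1cc(C=O)ccc1O | starting material
23 | 4-isopropoxy-3-methoxybenzaldehyde | COc1cc(C=O)ccc1OC(C)C | intermediate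
24 | 4-isopropoxy-3-methoxybenzyl alcohol | COc1cc(CO)ccc1OC(C)C | intermediate
25 | 4-isopropoxy-3-methoxybenzyl chloride | COc1cc(CCl)ccc1OC(C)C | intermediate
26 | (4-isopropoxy-3-methoxybenzyl)magnesium chloride | COc1cc(C[Mg]Cl)ccc1OC(C)C | intermediate (not isolated)
27 | (2S,3S)-2-(3,5-diisopropoxyphenyl)-3-(2,4-diisopropoxyphenyl)-4,6-diisopropoxy-1-(4-isopropoxy-3-methoxybenzyl)-2,3-dihydro-1H-inden-1-ol (C1 epimers) | COc1cc(CC2(O)c3cc(OC(C)C)cc(OC(C)C)c3[C@H](c3ccc(OC(C)C)cc3OC(C)C)[C@H]2c2cc(OC(C)C)cc(OC(C)C)c2)ccc1OC(C)C | intermediate (not isolated)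
28 | (1E,2S,3S)-2-(3,5-diisopropoxyphenyl)-3-(2,4-diisopropoxyphenyl)-4,6-diisopropoxy-1-(4-isopropoxy-3-methoxybenzylidene)-2,3-dihydro-1H-indene | COc1cc(/C=C2/c3cc(OC(C)C)cc(OC(C)C)c3[C@H](c3ccc(OC(C)C)cc3OC(C)C)[C@H]2c2cc(OC(C)C)cc(OC(C)C)c2)ccc1OC(C)C | intermediate
29 | (1E,2S,3S)-2-(3,5-dihydroxyphenyl)-3-(2,4-dihydroxyphenyl)-1-(4-hydroxy-3-methoxybenzylidene)-2,3-dihydro-1H-indene-4,6-diol | COc1cc(/C=C2/c3cc(O)cc(O)c3[C@H](c3ccc(O)cc3O)[C@H]2c2cc(O)cc(O)c2)ccc1O | target

Total step count: 18.
Longest linear sequence: 11 steps (steps 1, 2, 5, 6, 9, 10, 11, 12, 13, 17, 18, from triacetic acid lactone).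

Steps most likely to fail

1. Step 9 (proposed new method). The enol(ate) of 9 may be too hindered or too weakly nucleophilic for the copper allenylidene. Background ionisation of the very electron-rich acetate may erode enantiocontrol, and the product may cycloisomerise to a furan through enol oxygen attack on the copper-activated alkyne. The fallback uses known chemistry, sets out from ketone 9 and acetate 13 and returns at 14. Ketone 9 is converted (TMSOTf, Et3N, CH2Cl2, 0 °C) into its trimethylsilyl enol ether F1. F1 and 13 are combined with FeCl3 (5 mol %) in MeCN at 0 °C; ionisation of the ring C-stabilised propargylic acetate and Mukaiyama-type capture by the enol silane give the stereoisomer mixture of the pentynoyl pyrone F2. This SN1 substitution is not enantioselective, so F2 is resolved by preparative chromatography on a chiral stationary phase and the two (3R) epimers are pooled as 14.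

2. Step 11 (key step). Cycloaddition may not set in below the temperature at which the alkynylboronate is protodeboronated, or the enol oxygen may add to the alkyne. The fallback builds rings A and B by a Nazarov route. It sets out from benzyl alcohol 5 (with Grignard reagent 7 and aldehyde 11) and returns at 21, bypassing 14–20. MnO2 oxidation of 5 gives 3,5-diisopropoxybenzaldehyde F3. Addition of 7 gives 1,2-bis(3,5-diisopropoxyphenyl)ethanol F4, and Dess–Martin oxidation gives 1,2-bis(3,5-diisopropoxyphenyl)ethanone F5. Knoevenagel-type condensation with 11 (piperidine, AcOH, PhMe, Dean–Stark) gives the α-aryl chalcone F6. Nazarov cyclisation (BF3·OEt2, CH2Cl2) closes C3–C3a ortho/para to the two ring A ethers and, after DBU equilibration, should give the racemic trans-indanone F7. F7 is resolved on a chiral stationary phase to 21.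

3. Step 10. The amide base or the acetylide may attack the pyrone, the second deprotonation may be incomplete because the enolate binds the borate ester, or boron may be lost in the acidic quench. The fallback masks the ketone covalently; it sets out from 14 and returns at 17. LiHMDS and TMSCl (THF, −78 °C) give the trimethylsilyl enol ether F8. One equivalent of LDA then metalates only the alkyne, and iPrOBpin followed by one equivalent of HCl·Et2O gives the alkynylboronate silyl enol ether F9. A second equivalent of anhydrous HCl cleaves the silyl enol ether to 17.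

Further compounds
F1 | step 9 | 4-isopropoxy-6-[2-(3,5-diisopropoxyphenyl)-1-(trimethylsilyloxy)ethenyl]-2H-pyran-2-one | C[Si](C)(C)OC(=Cc1cc(OC(C)C)cc(OC(C)C)c1)C1=CC(OC(C)C)=CC(=O)O1
F2 | step 9 | 6-[2-(3,5-diisopropoxyphenyl)-3-(2,4-diisopropoxyphenyl)pent-4-ynoyl]-4-isopropoxy-2H-pyran-2-one (all stereoisomers) | CC(C)OC1=CC(=O)OC(=C1)C(=O)C(c1cc(OC(C)C)cc(OC(C)C)c1)C(c1ccc(OC(C)C)cc1OC(C)C)C#C
F3 | step 11 | 3,5-diisopropoxybenzaldehyde | O=Cc1cc(OC(C)C)cc(OC(C)C)c1
F4 | step 11 | 1,2-bis(3,5-diisopropoxyphenyl)ethanol (racemic) | OC(Cc1cc(OC(C)C)cc(OC(C)C)c1)c1cc(OC(C)C)cc(OC(C)C)c1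
F5 | step 11 | 1,2-bis(3,5-diisopropoxyphenyl)ethanone | O=C(Cc1cc(OC(C)C)cc(OC(C)C)c1)c1cc(OC(C)C)cc(OC(C)C)c1
F6 | step 11 | 1,2-bis(3,5-diisopropoxyphenyl)-3-(2,4-diisopropoxyphenyl)prop-2-en-1-one | O=C(c1cc(OC(C)C)cc(OC(C)C)c1)C(=Cc1ccc(OC(C)C)cc1OC(C)C)c1cc(OC(C)C)cc(OC(C)C)c1
F7 | step 11 | racemic trans-2-(3,5-diisopropoxyphenyl)-3-(2,4-diisopropoxyphenyl)-4,6-diisopropoxy-2,3-dihydro-1H-inden-1-one (both enantiomers) | O=C1c2cc(OC(C)C)cc(OC(C)C)c2[C@H](c2ccc(OC(C)C)cc2OC(C)C)[C@H]1c1cc(OC(C)C)cc(OC(C)C)c1.O=C1c2cc(OC(C)C)cc(OC(C)C)c2[C@@H](c2ccc(OC(C)C)cc2OC(C)C)[C@@H]1c1cc(OC(C)C)cc(OC(C)C)c1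
F8 | step 10 | trimethylsilyl enol ether of 14 (3R) | CC(C)OC1=CC(=O)OC(=C1)C(O[Si](C)(C)C)=C(c1cc(OC(C)C)cc(OC(C)C)c1)[C@@H](c1ccc(OC(C)C)cc1OC(C)C)C#C
F9 | step 10 | trimethylsilyl enol ether of 17 (3R) | CC(C)OC1=CC(=O)OC(=C1)C(O[Si](C)(C)C)=C(c1cc(OC(C)C)cc(OC(C)C)c1)[C@@H](c1ccc(OC(C)C)cc1OC(C)C)C#CB1OC(C)(C)C(C)(C)O1
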